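Start from the small charge: 26 mM of J, against a transfer that can deliver 248% of it by 4.0 min into a solution kept empty, so reckon by the level at which c_E stands along the way and not by the total supply.

J 26 mM; Q 6.1 mM (held); time 4.0 min

- J.E at 4.0 min, in percent of the J charged
- the change that raises the amount of J.E at 4.0 min, in percent of the J charged most ("none" if none brings more than 2 percentage points) (midnight / dusk / none)
- amount of J.E at 4.0 min, in percent of the J charged, after midnight

- midnight: doubling the transfer coefficient of step 2, all else as stated
- dusk: doubling the saturation concentration of Q, all else as stated

    J + E ⇌ J.E (K1 = 110 /M, k1 = 1.2 /M/s)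
    Q ⇌ E, rate k2*(csat - [E]) (k2 = 0.044 /s, csat = 6.1 mM)
    J ⇌ X (K3 = 0.31, k3 = 0.020 /s)

For the upper end of the bracket, an estimate, hold c_E at saturation and let J share its pool with X at equilibrium, which is fair because the relaxation half-life of 0.137 min is far shorter than the run. Then c_J.E climbs towards a ceiling of 33.9% of the J charged, in a pseudo-first-order approach at 0.990 /min, and reaches 33.2% by 4.0 min.

For the lower end of the bracket, also an estimate, replace the curve of c_E by its mean. What has been transferred stands as E or J.E, so divide c_E + c_J.E, with c_E at saturation and c_J.E at its ceiling, by k2 and the time, which gives 1.41 mM: this is the shortfall bound, the limit on the mean gap between saturation and c_E up to the time of reading, good while c_J.E stays under its ceiling. Hold c_E at 4.69 mM from the start, and c_J.E reaches 27.5%.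

Commit to the middle, 30.4%. Midnight, with k2 doubled, brings the bound down to 0.705 mM and lifts the lower figure to 30.5%, leaving the upper one in place, so the middle is 31.9%. Dusk raises the ceiling to 50.6%, while midnight leaves it unmoved, so choose dusk.

The forecast, which chose to “take E as quasi-steady”, gives 31.2%, dusk and 32.3%, and its first figure stands inside the bracket. The flask gives 30.8%, also inside it, with dusk as the best change, a gain of 18 percentage points against 1.5 points for midnight, and 32.3% after midnight.

Read the mean shortfall of this flask from its final c_E and c_J.E: it comes to 1.31 mM, under the bound of 1.41 mM. Carry the reckoning to the same flask read at 1.0 min, where the bound widens to 5.65 mM. The 4.42 mM of E and 12.8% of J.E in that flask read as a shortfall of 2.93 mM. Its upper figure falls to 21.3%, and that flask holds 12.8%.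

All constants belong to no real substance; what happens was integrated by code.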